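**Overview**
- **Cuts:** With the three phenols masked as allyl ethers and the side-chain alcohol as a silyl ether, ring C is cut at C4–C4a (intramolecular Friedel–Crafts acylation), then at O1–C2 (vinylic substitution). The C3/C4 unit is cut from ring B at C2–C3 (crossed Claisen condensation).
- **Fragments:** Ring B loses its two chains at the aryl–CH2 bonds (two separate phenoxide C-prenylations). Ring A goes back to a 4-O-methylgallate whose ester carbon is exchanged for the O1 oxygen.
- **Forward order:** Rings A and B are bought as benzoates and built up apart. They are joined through O1–C2 as an acyclic aryl enol ether that already holds the C3 methoxy group and the C2 aryl group, and ring C closes last.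
- **Enabling feature:** Ring A has oxygen at C5, C6 and C7 and hydrogen at C8, so its precursor is a 3,4,5-trioxygenated phenoxy ring with a mirror plane through O1 and the C6 methoxy group. Its two ortho carbons (future C4a and C8) are identical, each ortho to O1 and to one allyloxy group and para to the other, so closure at C4–C4a can give only the 5,6,7 pattern.
- **Stereochemistry:** There is no stereocentre. The E trisubstituted alkene comes from SeO2 oxidation of the methyl group trans to the chain in the first prenyl group, done before the second prenyl group is present.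

Key step: step 16

Remark: the tetrasubstituted alkene between the future C2 and C3 is expected as a mixture of isomers from step 9 to step 15. It is named and drawn throughout as the E isomer (acyl carbon cis to the heteroatom on the future C2), the one that cyclises, because step 16 lets both converge.

Abbreviations: TBDPS = tert-butyldiphenylsilyl; ArB = 4-(allyloxy)-3-[(E)-4-(TBDPS-oxy)-3-methylbut-2-enyl]-5-(3-methylbut-2-enyl)phenyl, that is, ring B with both chains.

**Step 1**
Reactants: 1 methyl 4-hydroxybenzoate; 2 prenyl bromide (1-bromo-3-methylbut-2-ene)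
Product: 4 methyl 4-hydroxy-3-(3-methylbut-2-enyl)benzoate, via sodium phenoxide 3 (not isolated)
Conditions: NaH (1.05 equiv), toluene, 0 °C to rt; then 2 (1.0 equiv), rt to 50 °C
Reagents that add atoms: none
Why: Ortho C-alkylation of a phenoxide, a reaction type well known for 4-hydroxybenzoates: in toluene the sodium salt reacts as a tight ion aggregate whose oxygen is shielded by the cation, so the allylic bromide is taken up at an ortho carbon (the para carbon is blocked by the ester) and tautomerisation restores the phenol.

**Step 2**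
Reactants: 4 methyl 4-hydroxy-3-(3-methylbut-2-enyl)benzoate
Product: 5 methyl 4-acetoxy-3-(3-methylbut-2-enyl)benzoate
Conditions: Ac2O, pyridine, DMAP (cat.), CH2Cl2, 0 °C to rt
Reagents that add atoms: acetic anhydride, CC(=O)OC(C)=O
Why: Routine O-acetylation, which keeps the ortho-prenylphenol from oxidative cyclisation in the next step and later leaves under conditions that cannot harm a methyl ester.

**Step 3**
Reactants: 5 methyl 4-acetoxy-3-(3-methylbut-2-enyl)benzoate
Product: 7 methyl 4-acetoxy-3-[(E)-4-hydroxy-3-methylbut-2-enyl]benzoate, via E enal 6 (not isolated)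
Conditions: SeO2 (0.5 equiv), t-BuOOH (2.5 equiv, in decane), CH2Cl2, 0 °C to rt; crude product, NaBH4, THF/MeOH, −20 °C
Reagents that add atoms: selenium dioxide, O=[Se]=O; tert-butyl hydroperoxide, CC(C)(C)OO
Why: Riley allylic oxidation with t-BuOOH as terminal oxidant: the ene reaction followed by a [2,3]-sigmatropic shift places oxygen on the methyl group trans to the chain and so fixes the E alkene of the target, and a short cold borohydride reduction returns the over-oxidised enal 6 to the same alcohol.

**Step 4**
Reactants: 7 methyl 4-acetoxy-3-[(E)-4-hydroxy-3-methylbut-2-enyl]benzoate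
Product: 9 methyl 4-hydroxy-3-[(E)-4-(TBDPS-oxy)-3-methylbut-2-enyl]benzoate, via silylated acetate 8 (not isolated)
Conditions: TBDPSCl (1.1 equiv), imidazole (2.2 equiv), DMF, 0 °C to rt; then MeOH, K2CO3 (2 equiv), rt
Reagents that add atoms: tert-butyldiphenylsilyl chloride, CC(C)(C)[Si](Cl)(c1ccccc1)c1ccccc1
Why: Silylation of the primary allylic alcohol followed in the same flask by methanolysis of the activated aryl acetate; methanol cannot change the methyl ester, the alkyl silyl ether is inert, and any phenol that had lost its acetate in step 3 and been silylated is set free again under these conditions.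

**Step 5**
Reactants: 9 methyl 4-hydroxy-3-[(E)-4-(TBDPS-oxy)-3-methylbut-2-enyl]benzoate; 2 prenyl bromide
Product: 11 methyl 4-hydroxy-3-[(E)-4-(TBDPS-oxy)-3-methylbut-2-enyl]-5-(3-methylbut-2-enyl)benzoate, via sodium phenoxide 10 (not isolated)
Conditions: NaH (1.05 equiv), toluene, 0 °C to rt; then 2 (1.2 equiv), rt to 50 °C
Reagents that add atoms: none
Why: Second phenoxide C-alkylation under the same non-polar conditions: only one ortho carbon is left and the para carbon is blocked, so C-attack has a single outcome, and because the first chain is already oxidised and silylated the two chains are never equivalent.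

**Step 6**
Reactants: 11 methyl 4-hydroxy-3-[(E)-4-(TBDPS-oxy)-3-methylbut-2-enyl]-5-(3-methylbut-2-enyl)benzoate
Product: 12 methyl 4-(allyloxy)-3-[(E)-4-(TBDPS-oxy)-3-methylbut-2-enyl]-5-(3-methylbut-2-enyl)benzoate (ArB–CO2Me)
Conditions: allyl bromide (1.5 equiv), K2CO3 (2 equiv), DMF, rt to 40 °C
Reagents that add atoms: allyl bromide, C=CCBr
Why: Williamson etherification in a dipolar aprotic solvent, which overcomes the crowding of the 2,6-dialkylphenoxide; the allyl ether withstands the base, enolate and acylation chemistry ahead and leaves at the end without strong acid or hydrogen, neither of which the prenyl groups would tolerate.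

**Step 7**
Reactants: 12 ArB–CO2Me
Product: 13 4-(allyloxy)-3-[(E)-4-(TBDPS-oxy)-3-methylbut-2-enyl]-5-(3-methylbut-2-enyl)benzoic acid (ArB–CO2H)
Conditions: LiOH·H2O (5 equiv), THF/MeOH/H2O, 50 °C; then 1 M HCl to pH 4, 0 °C
Reagents that add atoms: lithium hydroxide, [Li+].[OH-]
Why: Saponification of an unhindered methyl benzoate, to which the allyl ether, the alkenes and the primary TBDPS ether are inert.

**Step 8**
Reactants: 13 ArB–CO2H; 14 methyl methoxyacetate
Product: 17 methyl 3-ArB-2-methoxy-3-oxopropanoate (racemic), via acyl imidazolide 15 (not isolated), via lithium enolate 16 (not isolated)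
Conditions: 13, 1,1'-carbonyldiimidazole (1.1 equiv), THF, rt; added to 14 (3.0 equiv) and LiN(i-Pr)2 (3.1 equiv), THF, −78 °C, then to −20 °C; AcOH quench
Reagents that add atoms: none
Why: Crossed Claisen condensation made one-directional by an acyl donor without α hydrogen: the acyl imidazolide, formed without acid, is C-acylated by the preformed lithium enolate (in excess, since free imidazole and the acidic product each consume base), which forms the future C2–C3 bond, and the new stereocentre is racemic and is erased in the next step.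

**Step 9**
Reactants: 17 methyl 3-ArB-2-methoxy-3-oxopropanoate
Product: 19 methyl (E)-3-ArB-3-chloro-2-methoxyacrylate, via enoloxyphosphonium chloride 18 (not isolated)
Conditions: Ph3PCl2 (1.3 equiv), Et3N (1.5 equiv), MeCN/CH2Cl2, 0 to 40 °C
Reagents that add atoms: dichlorotriphenylphosphorane, ClP(Cl)(c1ccccc1)(c1ccccc1)c1ccccc1
Why: Deoxychlorination of a 1,3-dicarbonyl compound with a chlorophosphonium reagent: the enolate oxygen binds to phosphorus and chloride then displaces triphenylphosphine oxide by addition–elimination at the activated carbon, while Et3N keeps the medium free of HCl so that the prenyl, allyl and silyl groups are spared.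

**Step 10**
Reactants: 20 methyl 3,5-dihydroxy-4-methoxybenzoate
Product: 21 methyl 3,5-bis(allyloxy)-4-methoxybenzoate
Conditions: allyl bromide (2.5 equiv), K2CO3 (3 equiv), DMF, rt
Reagents that add atoms: allyl bromide, C=CCBr
Why: Double Williamson etherification of two equivalent phenols, which keeps the mirror symmetry of ring A.

**Step 11**
Reactants: 21 methyl 3,5-bis(allyloxy)-4-methoxybenzoate
Product: 22 [3,5-bis(allyloxy)-4-methoxyphenyl]methanol
Conditions: LiAlH4, THF, 0 °C
Reagents that add atoms: none
Why: Hydride reduction of the ester to the benzylic alcohol, with aryl allyl ethers inert to LiAlH4.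

**Step 12**
Reactants: 22 [3,5-bis(allyloxy)-4-methoxyphenyl]methanol
Product: 23 3,5-bis(allyloxy)-4-methoxybenzaldehyde
Conditions: MnO2 (activated, 10 equiv), CH2Cl2, rt
Reagents that add atoms: none
Why: Heterogeneous MnO2 oxidation, selective for benzylic alcohols, which stops at the aldehyde and leaves the allyl ethers alone.

**Step 13**
Reactants: 23 3,5-bis(allyloxy)-4-methoxybenzaldehyde
Product: 25 3,5-bis(allyloxy)-4-methoxyphenol, via aryl formate 24 (not isolated)
Conditions: mCPBA (1.2 equiv), CH2Cl2, 0 °C to rt; wash (aq. Na2S2O3, NaHCO3); crude formate, K2CO3 (0.2 equiv), MeOH, 0 °C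
Reagents that add atoms: 3-chloroperoxybenzoic acid, OOC(=O)c1cccc(Cl)c1
Why: Baeyer–Villiger oxidation with a Dakin-type outcome: the electron-rich aryl group migrates to the peracid oxygen much faster than the monosubstituted allyl alkenes are epoxidised, and the aryl formate is methanolysed at once to the symmetric phenol.

**Step 14**
Reactants: 19 methyl (E)-3-ArB-3-chloro-2-methoxyacrylate; 25 3,5-bis(allyloxy)-4-methoxyphenol
Product: 26 methyl (E)-3-ArB-3-[3,5-bis(allyloxy)-4-methoxyphenoxy]-2-methoxyacrylate
Conditions: K2CO3 (1.5 equiv), DMF, argon, 70 °C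
Reagents that add atoms: none
Why: Vinylic nucleophilic substitution by addition–elimination, the classical entry to β-aryloxycinnamates from β-halo enoates: the loosely paired potassium phenoxide in DMF attacks through oxygen at the ester-activated β carbon and chloride leaves, which forms O1–C2 well below the temperature of any aromatic Claisen rearrangement.

**Step 15**
Reactants: 26 methyl (E)-3-ArB-3-[3,5-bis(allyloxy)-4-methoxyphenoxy]-2-methoxyacrylate
Product: 27 (E)-3-ArB-3-[3,5-bis(allyloxy)-4-methoxyphenoxy]-2-methoxyacrylic acid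
Conditions: LiOH·H2O (5 equiv), THF/MeOH/H2O, 40 °C; then 1 M HCl to pH 4, 0 °C
Reagents that add atoms: lithium hydroxide, [Li+].[OH-]
Why: Saponification as practised on β-aryloxycinnamates: the aryloxy donor makes the enoate a vinylogous carbonate, so hydroxide goes to the ester carbonyl and not to the β carbon, and cold, mild acidification avoids decarboxylation of the acid.

**Step 16**
Reactants: 27 (E)-3-ArB-3-[3,5-bis(allyloxy)-4-methoxyphenoxy]-2-methoxyacrylic acid
Product: 29 5,7-bis(allyloxy)-2-ArB-3,6-dimethoxy-4H-chromen-4-one, via mixed anhydride 28 (not isolated)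
Conditions: (CF3CO)2O (1.5 equiv), 2,6-di-tert-butyl-4-methylpyridine (3.5 equiv), CH2Cl2 (dilute, dry), 0 °C to rt
Reagents that add atoms: none
Why: Trifluoroacetic anhydride turns the acid into the mixed anhydride 28, which ionises to an acylium ion delocalised onto the future C2 as a ketene–oxocarbenium form supported by O1 and ring B, so the C2–C3 bond becomes nearly single and both alkene isomers reach the rotamer with the acyl carbon next to the phenoxy ring. An ortho carbon of that ring (future C4a) attacks the acyl carbon (future C4), and the hindered pyridine takes the proton from the arenium ion to give the 4-pyranone. The closest known reaction type is the Ruhemann-type flavone synthesis, the intramolecular Friedel–Crafts acylation of β-aryloxycinnamic acids, run here with the mixed-anhydride activation that is established for very electron-rich arenes. Ring C closes in a six-membered 6-exo mode, the attacked C=O staying outside the new ring, and no stereocentre is formed. Regioselectivity on ring A is settled by symmetry, since the two ortho carbons are identical, and chemoselectivity over a five-membered closure onto ring B (whose free carbons lie meta to its only oxygen) and over the side-chain alkenes is secured by the phloroglucinol-like activation and the proximity of the ring A ortho carbon. The buffer binds the trifluoroacetic acid released, so the trisubstituted alkenes, the aryl enol ether and the silyl ether are not protonated and no Lewis acid that could strip the C5 allyl ether is needed.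

**Step 17**
Reactants: 29 5,7-bis(allyloxy)-2-ArB-3,6-dimethoxy-4H-chromen-4-one
Product: 30 5,7-dihydroxy-2-{4-hydroxy-3-[(E)-4-(TBDPS-oxy)-3-methylbut-2-enyl]-5-(3-methylbut-2-enyl)phenyl}-3,6-dimethoxy-4H-chromen-4-one
Conditions: Pd(PPh3)4 (10 mol %), morpholine (10 equiv), THF, rt
Reagents that add atoms: none
Why: Tsuji–Trost-type deallylation: zerovalent palladium ionises the three aryl allyl ethers, whose phenoxides are good leaving groups because each is conjugated with the pyranone carbonyl, and excess morpholine traps the π-allyl complexes irreversibly, while the prenyl groups and the allylic silyl ether offer no leaving group.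

**Step 18**
Reactants: 30 5,7-dihydroxy-2-{4-hydroxy-3-[(E)-4-(TBDPS-oxy)-3-methylbut-2-enyl]-5-(3-methylbut-2-enyl)phenyl}-3,6-dimethoxy-4H-chromen-4-one
Product: 31 dodoviscin G
Conditions: Bu4NF (3 equiv), AcOH (3 equiv), THF, 0 °C to rt
Reagents that add atoms: none
Why: Fluoride-induced silyl ether cleavage driven by the Si–F bond, buffered with acetic acid so that the three phenols stay protonated and the ortho-prenylphenol meets neither strong base nor an acid able to close a chroman, with the E alkene untouched.

**Compound list**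
1 | methyl 4-hydroxybenzoate | COC(=O)c1ccc(O)cc1 | starting material
2 | prenyl bromide | CC(C)=CCBr | starting material
3 | sodium 4-(methoxycarbonyl)phenoxide | COC(=O)c1ccc([O-])cc1.[Na+] | intermediate
4 | methyl 4-hydroxy-3-(3-methylbut-2-enyl)benzoate | COC(=O)c1ccc(O)c(CC=C(C)C)c1 | intermediate
5 | methyl 4-acetoxy-3-(3-methylbut-2-enyl)benzoate | COC(=O)c1ccc(OC(C)=O)c(CC=C(C)C)c1 | intermediate
6 | methyl 4-acetoxy-3-[(E)-3-methyl-4-oxobut-2-enyl]benzoate | COC(=O)c1ccc(OC(C)=O)c(C/C=C(\C)C=O)c1 | intermediate
7 | methyl 4-acetoxy-3-[(E)-4-hydroxy-3-methylbut-2-enyl]benzoate | COC(=O)c1ccc(OC(C)=O)c(C/C=C(\C)CO)c1 | intermediate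
8 | methyl 4-acetoxy-3-[(E)-4-(TBDPS-oxy)-3-methylbut-2-enyl]benzoate | COC(=O)c1ccc(OC(C)=O)c(C/C=C(\C)CO[Si](c2ccccc2)(c2ccccc2)C(C)(C)C)c1 | intermediate
9 | methyl 4-hydroxy-3-[(E)-4-(TBDPS-oxy)-3-methylbut-2-enyl]benzoate | COC(=O)c1ccc(O)c(C/C=C(\C)CO[Si](c2ccccc2)(c2ccccc2)C(C)(C)C)c1 | intermediate
10 | sodium phenoxide of 9 | COC(=O)c1ccc([O-])c(C/C=C(\C)CO[Si](c2ccccc2)(c2ccccc2)C(C)(C)C)c1.[Na+] | intermediate
11 | methyl 4-hydroxy-3-[(E)-4-(TBDPS-oxy)-3-methylbut-2-enyl]-5-(3-methylbut-2-enyl)benzoate | COC(=O)c1cc(CC=C(C)C)c(O)c(C/C=C(\C)CO[Si](c2ccccc2)(c2ccccc2)C(C)(C)C)c1 | intermediate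
12 | methyl 4-(allyloxy)-3-[(E)-4-(TBDPS-oxy)-3-methylbut-2-enyl]-5-(3-methylbut-2-enyl)benzoate | COC(=O)c1cc(CC=C(C)C)c(OCC=C)c(C/C=C(\C)CO[Si](c2ccccc2)(c2ccccc2)C(C)(C)C)c1 | intermediate
13 | 4-(allyloxy)-3-[(E)-4-(TBDPS-oxy)-3-methylbut-2-enyl]-5-(3-methylbut-2-enyl)benzoic acid | OC(=O)c1cc(CC=C(C)C)c(OCC=C)c(C/C=C(\C)CO[Si](c2ccccc2)(c2ccccc2)C(C)(C)C)c1 | intermediate
14 | methyl methoxyacetate | COCC(=O)OC | starting material
15 | N-acylimidazole of acid 13 | O=C(n1ccnc1)c1cc(CC=C(C)C)c(OCC=C)c(C/C=C(\C)CO[Si](c2ccccc2)(c2ccccc2)C(C)(C)C)c1 | intermediate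
16 | lithium enolate of methyl methoxyacetate (chelated form) | [Li+].CO/C=C(\[O-])OC | intermediate
17 | methyl 3-ArB-2-methoxy-3-oxopropanoate (racemic, enolisable) | COC(=O)C(OC)C(=O)c1cc(CC=C(C)C)c(OCC=C)c(C/C=C(\C)CO[Si](c2ccccc2)(c2ccccc2)C(C)(C)C)c1 | intermediate
18 | enoloxytriphenylphosphonium chloride of 17 | COC(=O)/C(OC)=C(\O[P+](c1ccccc1)(c1ccccc1)c1ccccc1)c1cc(CC=C(C)C)c(OCC=C)c(C/C=C(\C)CO[Si](c2ccccc2)(c2ccccc2)C(C)(C)C)c1.[Cl-] | intermediate
19 | methyl (E)-3-ArB-3-chloro-2-methoxyacrylate | COC(=O)/C(OC)=C(\Cl)c1cc(CC=C(C)C)c(OCC=C)c(C/C=C(\C)CO[Si](c2ccccc2)(c2ccccc2)C(C)(C)C)c1 | intermediate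
20 | methyl 3,5-dihydroxy-4-methoxybenzoate | COC(=O)c1cc(O)c(OC)c(O)c1 | starting material
21 | methyl 3,5-bis(allyloxy)-4-methoxybenzoate | COC(=O)c1cc(OCC=C)c(OC)c(OCC=C)c1 | intermediate
22 | [3,5-bis(allyloxy)-4-methoxyphenyl]methanol | OCc1cc(OCC=C)c(OC)c(OCC=C)c1 | intermediate
23 | 3,5-bis(allyloxy)-4-methoxybenzaldehyde | O=Cc1cc(OCC=C)c(OC)c(OCC=C)c1 | intermediate
24 | 3,5-bis(allyloxy)-4-methoxyphenyl formate | O=COc1cc(OCC=C)c(OC)c(OCC=C)c1 | intermediate
25 | 3,5-bis(allyloxy)-4-methoxyphenol | COc1c(OCC=C)cc(O)cc1OCC=C | intermediate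
26 | methyl (E)-3-ArB-3-[3,5-bis(allyloxy)-4-methoxyphenoxy]-2-methoxyacrylate | COC(=O)/C(OC)=C(\Oc1cc(OCC=C)c(OC)c(OCC=C)c1)c1cc(CC=C(C)C)c(OCC=C)c(C/C=C(\C)CO[Si](c2ccccc2)(c2ccccc2)C(C)(C)C)c1 | intermediate
27 | (E)-3-ArB-3-[3,5-bis(allyloxy)-4-methoxyphenoxy]-2-methoxyacrylic acid | OC(=O)/C(OC)=C(\Oc1cc(OCC=C)c(OC)c(OCC=C)c1)c1cc(CC=C(C)C)c(OCC=C)c(C/C=C(\C)CO[Si](c2ccccc2)(c2ccccc2)C(C)(C)C)c1 | intermediate
28 | mixed anhydride of 27 with trifluoroacetic acid | O=C(OC(=O)C(F)(F)F)/C(OC)=C(\Oc1cc(OCC=C)c(OC)c(OCC=C)c1)c1cc(CC=C(C)C)c(OCC=C)c(C/C=C(\C)CO[Si](c2ccccc2)(c2ccccc2)C(C)(C)C)c1 | intermediate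
29 | 5,7-bis(allyloxy)-2-ArB-3,6-dimethoxy-4H-chromen-4-one | COc1c(OCC=C)cc2oc(-c3cc(CC=C(C)C)c(OCC=C)c(C/C=C(\C)CO[Si](c4ccccc4)(c4ccccc4)C(C)(C)C)c3)c(OC)c(=O)c2c1OCC=C | intermediate
30 | 5,7-dihydroxy-2-{4-hydroxy-3-[(E)-4-(TBDPS-oxy)-3-methylbut-2-enyl]-5-(3-methylbut-2-enyl)phenyl}-3,6-dimethoxy-4H-chromen-4-one | COc1c(O)cc2oc(-c3cc(CC=C(C)C)c(O)c(C/C=C(\C)CO[Si](c4ccccc4)(c4ccccc4)C(C)(C)C)c3)c(OC)c(=O)c2c1O | intermediate
31 | dodoviscin G | COc1c(O)cc2oc(-c3cc(CC=C(C)C)c(O)c(C/C=C(\C)CO)c3)c(OC)c(=O)c2c1O | target

**Step count**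
Total step count: 18.
Longest linear sequence: 14 (steps 1 to 9, then 14 to 18). Steps 10 to 13 form the ring A branch.

**Steps most likely to fail**

1. **Step 14.**
   - What may go wrong: slow addition of the phenoxide to a crowded β carbon that is deactivated by the α-methoxy group and by ring B, or attack through an ortho carbon of the ambident phenoxide in place of oxygen.
   - Fallback: the addition–elimination is replaced by a copper-catalysed Ullmann-type vinylation, which does not depend on the electrophilicity of the alkene and couples at oxygen only.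
   - It sets out from β-keto ester 17. With Ph3PBr2 and Et3N, in the manner of step 9, this should give the β-bromo-α-methoxycinnamate F1.
   - Coupling of F1 with phenol 25 (CuI, N,N-dimethylglycine, Cs2CO3, dioxane, 80 °C) comes back to the route at 26.

2. **Step 16.**
   - What may go wrong: too little ionisation of the buffered mixed anhydride, so that reversion to the acid and decarboxylation take over. Protonation of the side-chain alkenes could follow once stronger activation is tried.
   - Fallback: the same C4–C4a bond is made under basic conditions by a Parham cyclisation, in which the ring A carbon is made nucleophilic by halogen–metal exchange.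
   - It sets out from phenol 25, which with N-iodosuccinimide (MeCN, −20 °C) should give 3,5-bis(allyloxy)-2-iodo-4-methoxyphenol F2.
   - F2 is joined to chloride 19 as in step 14 to give the iodinated aryloxycinnamate F3.
   - Treatment with iPrMgCl·LiCl (THF, −40 °C) forms the arylmagnesium chloride F4, which attacks the neighbouring methyl ester and expels methoxide. This comes back at 29 and also saves step 15.
   - Only the isomer with the ester cis to the aryloxy group can close. The other would be re-equilibrated by warming with a little phenoxide.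

3. **Step 9.**
   - What may go wrong: incomplete capture of the poorly enolised keto ester, slow displacement of the phosphine oxide at the crowded carbon, or exchange of the allylic silyl ether for chloride by excess reagent.
   - Fallback: the halide is given up for an enol sulfonate. It sets out from 17, which with TsCl, N-methylimidazole and Et3N (CH2Cl2, 0 °C) should give the enol tosylate F5.
   - F5 is treated directly with phenol 25 and K2CO3 in DMF, as is known for tosyloxy derivatives of cyclic β-keto esters. This comes back at 26, so that 19 is bypassed.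

**Further compounds**
F1 | step 14 | methyl (E)-3-ArB-3-bromo-2-methoxyacrylate | COC(=O)/C(OC)=C(\Br)c1cc(CC=C(C)C)c(OCC=C)c(C/C=C(\C)CO[Si](c2ccccc2)(c2ccccc2)C(C)(C)C)c1
F2 | step 16 | 3,5-bis(allyloxy)-2-iodo-4-methoxyphenol | COc1c(OCC=C)cc(O)c(I)c1OCC=C
F3 | step 16 | methyl (E)-3-ArB-3-[3,5-bis(allyloxy)-2-iodo-4-methoxyphenoxy]-2-methoxyacrylate | COC(=O)/C(OC)=C(\Oc1cc(OCC=C)c(OC)c(OCC=C)c1I)c1cc(CC=C(C)C)c(OCC=C)c(C/C=C(\C)CO[Si](c2ccccc2)(c2ccccc2)C(C)(C)C)c1
F4 | step 16 | arylmagnesium chloride derived from F3 | COC(=O)/C(OC)=C(\Oc1cc(OCC=C)c(OC)c(OCC=C)c1[Mg]Cl)c1cc(CC=C(C)C)c(OCC=C)c(C/C=C(\C)CO[Si](c2ccccc2)(c2ccccc2)C(C)(C)C)c1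
F5 | step 9 | methyl (E)-3-ArB-2-methoxy-3-(4-toluenesulfonyloxy)acrylate | COC(=O)/C(OC)=C(\OS(=O)(=O)c1ccc(C)cc1)c1cc(CC=C(C)C)c(OCC=C)c(C/C=C(\C)CO[Si](c2ccccc2)(c2ccccc2)C(C)(C)C)c1
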